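The earlier runs and the new flask were generated by integration from invented constants; scatter was added.

| setting | east | north-east | north-west | red | blue |
|---|---|---|---|---|---|
| left-handed substrate | 0.050 M | 0.050 M | 0.050 M | 0.050 M | 0.050 M |
| right-handed substrate | 0.050 M | 0.050 M | 0.050 M | 0.050 M | 0.050 M |
| partner | 1 equiv | 1 equiv | 1 equiv | 1.00 equiv | 1.00 equiv |
| free catalyst | 1.1 mol% | 1.6 mol% | 2.7 mol% | 2.5 mol% | 1.2 mol% |
| impurity | 0.29 mM | 0.29 mM | 0.29 mM | 0.29 mM | 0.29 mM |
| remark | run made earlier | run made earlier | run made earlier |  |  |
| time |  |  |  | 20 min | 20 min |

| run | time / min | left-handed product / % | right-handed product / % | left-handed substrate / % |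
|---|---|---|---|---|
| east | 4.00 | 14.1 | 12.3 | 36.6 |
| east | 8.00 | 17.2 | 16.0 | 31.5 |
| east | 12.0 | 19.5 | 17.4 | 30.6 |
| east | 15.0 | 20.5 | 18.1 | 29.8 |
| east | 20.0 | 21.4 | 19.3 | 29.9 |
| north-east | 2.00 | 13.6 | 13.1 | 36.9 |
| north-east | 5.00 | 18.5 | 17.1 | 29.7 |
| north-east | 10.0 | 23.1 | 20.3 | 27.3 |
| north-east | 15.0 | 23.4 | 20.4 | 26.5 |
| north-east | 20.0 | 23.1 | 20.0 | 26.0 |
| north-west | 4.00 | 22.6 | 20.2 | 26.5 |
| north-west | 8.00 | 23.5 | 21.6 | 26.4 |
| north-west | 12.0 | 24.0 | 22.7 | 25.5 |
| north-west | 15.0 | 24.5 | 21.0 | 24.3 |
| north-west | 20.0 | 24.9 | 22.1 | 24.5 |

(readings scatter by 0.5 percentage points)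

* which of the two ends with the higher excess of left-handed product over right-handed product in the product ("neither" if they lie within 2 percentage points) (red / blue / neither)
* excess of left-handed product over right-handed product in the product at the end, red
* excess of left-handed product over right-handed product in the product at the end, blue

- free catalyst is single-handed; left-handed substrate and right-handed substrate are mirror images of each other, charged as a racemate, each of them at the stated concentration
- the analysis behind the earlier runs scatters by 0.5 percentage points, standard deviation
- an excess is below zero if the other one leads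

Slowness in the earlier runs turns into a near halt with substrate left: between 8.00 min and 20.0 min the north-west run adds 1.4 percentage points of left-handed product, while its left-handed substrate still reads 24.5%. So the question is how far each hand has gone at the halt. The nearest loadings stand in for the new flasks: north-west for red, east for blue.

The first way reads the excess straight from the products at 20.0 min:

north-west 5.96%; east 5.16%

The second way avoids the left-handed product. Let f_L be the fraction of the left-handed charge left, from the left-handed substrate reading, and f_R that of the right-handed charge, from the right-handed product reading; each hand is half of the percent base. The last readings give: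

ln f_L / ln f_R = 1.05, 1.28, 1.22; mean s = 1.19

This mean, the logarithm of the left-handed fraction left over that of the right-handed, is the selectivity factor. With f_L = f_R^s, the excess follows:

e = (f_R − f_L)/(2 − f_R − f_L)

red, f_R = 0.558: e = 6.09%
blue, f_R = 0.614: e = 6.44%

The two ways share the right-handed product but take the left hand from different readings. For red they agree. For blue they part by 1.3 points, less than the 1.7 points scatter of one direct excess, so the readings fault neither way and both values stand. By the second way my blue stands 0.35 points above my red, and by the first way north-west stands 0.8 points above east, each inside the margin: neither.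

The forecast also says neither, with 5.9% for red and 6.1% for blue, lower than my values, on the ground that “both end near 6%”.

    free catalyst + left-handed substrate ⇌ catalyst intermediate A (K = 7.20 /M, k = 120 /M/s)
    free catalyst + right-handed substrate ⇌ catalyst intermediate B (K = 15.0 /M, k = 400 /M/s)
    partner + catalyst intermediate A → free catalyst + left-handed product (k = 40.0 /M/s)
    partner + catalyst intermediate B → free catalyst + right-handed product (k = 16.0 /M/s)
    free catalyst + impurity → spent catalyst (k = 100 /M/s)
    partner → decomposed reagent (k = 3.70 × 10⁻⁴ /s)
    partner ⇌ dormant form (K = 0.800, k = 8.20 × 10⁻⁴ /s)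

The flask gives neither: red 5.35%, blue 5.50%. The nearest partner charge at which blue's excess has moved by 5 points is 3.19 equiv. In red, 55% of the right-handed substrate remains, and s turns this into 6.04%. Red's neighbour with 2.50 equiv of partner keeps 1.2% of its right-handed substrate; s turns this into 0.328%, and that flask gives 0.278%.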